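Side product came slowly in the autumn run. It crept from 17.0% at 3.00 d to 21.0% at 12.0 d, while target read 59.0% at 12.0 d. So I read the ratio of target to side product late, from 12.0 d onward.

| flask | substrate | coupling partner | capture agent | remark | time |
|---|---|---|---|---|---|
| autumn | 1.4 M | 1.8 M | 0.10 M | run made earlier |  |
| midnight | 2.2 M | 1.8 M | 0.10 M | run made earlier |  |
| winter | 1 M | 0.90 M | 0.10 M | run made earlier |  |
| flask | 1.0 M | 1.80 M | 0.100 M |  | 15 d |

| run | time / d | target / % | side product / % |
|---|---|---|---|
| autumn | 3.00 | 58.8 | 17.0 |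
| autumn | 6.00 | 58.8 | 19.4 |
| autumn | 10.0 | 58.8 | 21.7 |
| autumn | 12.0 | 59.0 | 21.0 |
| autumn | 15.0 | 58.1 | 21.1 |
| autumn | 20.0 | 58.0 | 21.8 |
| midnight | 3.00 | 62.4 | 13.4 |
| midnight | 6.00 | 61.6 | 15.1 |
| midnight | 10.0 | 62.6 | 15.6 |
| midnight | 12.0 | 62.0 | 16.7 |
| midnight | 15.0 | 62.0 | 17.5 |
| midnight | 20.0 | 62.4 | 17.0 |
| winter | 4.00 | 73.0 | 7.7 |
| winter | 8.00 | 74.2 | 8.8 |
| winter | 10.0 | 72.1 | 10.0 |
| winter | 15.0 | 74.3 | 9.8 |
| winter | 20.0 | 72.9 | 9.4 |

(readings scatter by 0.5 percentage points)

- ratio of target to side product at 1.0 h
- ratio of target to side product at 15 d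
- which of target and side product there is more of at 15 d

- the numbers in the tables scatter with a standard deviation of 0.5 percentage points

I read the late autumn ratio as 2.74. I read the late midnight ratio as 3.64, higher than the autumn reading. Those runs share a partner charge, so I compared them by load, the substrate charged as a fraction of the partner charged: 0.778 in autumn, 1.22 at midnight. The load slope, the rise of the ratio per unit of load at that partner charge, came to 2.03.

The new flask has the same partner charge and a load of 0.556, below autumn's. So I took 2.74 as my upper bound. The slope then gave a small correction, 0.451, and the line reached 2.29. I took that as my lower bound, a judgement: I expected the fall to flatten as load shrank. Both bounds exceed 1, so I expected target to lead. The readings start at 3.00 d, far later than 1.0 h, so I set no bracket for the early ratio.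

The forecast, reached by another route, put the ratio at 2.4 (2 to 2.9) at 15 d and at 4 at 1.0 h, reasoning that “side would then be held back”.

The new flask gave 2.41 at 15 d, inside my bracket, with 57.1% target against 23.7% side product. At 1.0 h it gave 77.6.

    substrate + coupling partner → intermediate A (k = 0.0270 M⁻¹ h⁻¹)
    coupling partner + intermediate A → side product (k = 0.0170 M⁻¹ h⁻¹)
    substrate → target (k = 0.0560 h⁻¹)
    intermediate A ⇌ intermediate B (K = 2.10, k = 0.0320 h⁻¹)
    intermediate B ⇌ intermediate C (K = 39.0, k = 0.0200 h⁻¹)
    capture agent + intermediate B → trapped intermediate (k = 0.00500 M⁻¹ h⁻¹)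
    target → over-reaction product (k = 1.70 × 10⁻⁵ h⁻¹)

A neighbouring flask kept the partner charge and took 1.7 M of substrate, a load of 0.944, between the autumn and midnight loads. The load slope, carried up from autumn, gave 3.08. That flask gave 3.05, below the line and above the autumn ratio. It held 59.9% target and 19.7% side product at 15.0 d.

The readings are simulated with made-up constants, noise included.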